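Ring locants: C1 carries the alkyne, C2 is the olefinic CH, C3 bears OAc, C4 OMe, C5 and C6 the hydroxyls. The route rests on cutting C1–C6, because the sp2 carbon C1 can act as a vinyl nucleophile toward a C6 carbonyl. What remains, C2–C6, is L-arabinose read from its C5 to its C1. One chromium-mediated, nickel-catalysed closure then builds the C1–C6 bond, the cyclohexene ring and the C6 stereocentre while side chain, acetate and methyl ether are already in place. Its precursor is an acyclic Z-bromoenyne aldehyde: Br on C1 cis to C3, CHO as C6, triethylsilyl ethers on O5 and on the tertiary alcohol.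

Key step: step 18

Remark on the chemistry: on the ring C3/C4 are cis, C4/C5 trans and C5/C6 cis, and C3, C4, C5 have the spatial arrangement of C4, C3, C2 of L-arabinose, so the L-sugar leads to the required enantiomer; C6 is carried as a primary triethylsilyl ether rather than as an acetal or thioacetal, so that the aldehyde is released without acid or thiophilic metal salts next to the enyne and the tertiary allylic silyl ether; sugar locants are used for 1–13, ring locants from 22 on.

Step 1
Reactants: 1 L-arabinose
Product: 2 5-O-(tert-butyldiphenylsilyl)-L-arabinofuranose (anomeric mixture)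
Conditions: TBDPSCl (1.05 equiv), imidazole, DMF, 0 °C to rt
Reagents that add atoms: tert-butyldiphenylsilyl chloride, CC(C)(C)[Si](Cl)(c1ccccc1)c1ccccc1
Why: Regioselective silylation: the bulky chlorosilane should react only with a primary hydroxyl, which exists only in the furanose form, so mutarotation drains the sugar into the 5-O-silyl furanose while sugar C2, C3 and C4 stay untouched.

Step 2
Reactants: 2 5-O-(tert-butyldiphenylsilyl)-L-arabinofuranose
Product: 3 5-O-(tert-butyldiphenylsilyl)-1,2-O-isopropylidene-β-L-arabinofuranose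
Conditions: 2,2-dimethoxypropane, TsOH·H2O (cat.), acetone, rt
Reagents that add atoms: 2,2-dimethoxypropane, COC(C)(C)OC
Why: Acid-catalysed transketalisation: on the furanose only O1 and O2 can become cis (O2 and O3 are trans), so the cis-fused 1,2-dioxolane should form, which fixes the anomeric centre as β, masks C1, ties up O2 and O4 and leaves O3 as the only free hydroxyl.

Step 3
Reactants: 3 5-O-(tert-butyldiphenylsilyl)-1,2-O-isopropylidene-β-L-arabinofuranose
Product: 4 5-O-(tert-butyldiphenylsilyl)-1,2-O-isopropylidene-3-O-methyl-β-L-arabinofuranose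
Conditions: NaH, MeI, THF, 0 °C to rt
Reagents that add atoms: iodomethane, CI
Why: Williamson etherification of the single free hydroxyl; a silyl shift from O5 to the O3 alkoxide is disfavoured because C5 and O3 lie on opposite faces of the furanose.

Step 4
Reactants: 4 5-O-(tert-butyldiphenylsilyl)-1,2-O-isopropylidene-3-O-methyl-β-L-arabinofuranose
Product: 5 1,2-O-isopropylidene-3-O-methyl-β-L-arabinofuranose
Conditions: TBAF, THF, 0 °C to rt
Reagents that add atoms: none
Why: Fluoride-induced desilylation driven by the strong Si–F bond; ketal and methyl ether are inert to fluoride.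

Step 5
Reactants: 5 1,2-O-isopropylidene-3-O-methyl-β-L-arabinofuranose
Product: 6 1,2-O-isopropylidene-3-O-methyl-β-L-arabino-pentodialdo-1,4-furanose
Conditions: DMP, CH2Cl2, rt; used without chromatography
Reagents that add atoms: none
Why: Dess–Martin oxidation under near-neutral conditions stops at the aldehyde and should spare sugar C4, whose 3,4-trans arrangement is in any case the more stable one.

Step 6
Reactants: 6 1,2-O-isopropylidene-3-O-methyl-β-L-arabino-pentodialdo-1,4-furanose
Product: 7 6,6-dibromo-5,6-dideoxy-1,2-O-isopropylidene-3-O-methyl-β-L-arabino-hex-5-enofuranose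
Conditions: CBr4, PPh3, Zn dust, CH2Cl2, rt (ylide preformed); then 6, 0 °C to rt
Reagents that add atoms: carbon tetrabromide, BrC(Br)(Br)Br
Why: Ramirez dibromoolefination (first stage of the Corey–Fuchs sequence): the preformed ylide Ph3P=CBr2 undergoes a Wittig reaction with the aldehyde, and zinc dust keeps the medium free of Ph3PBr2, which protects the ketal.

Step 7
Reactants: 7 6,6-dibromo-5,6-dideoxy-1,2-O-isopropylidene-3-O-methyl-β-L-arabino-hex-5-enofuranose
Product: 9 6,6-dibromo-5,6-dideoxy-3-O-methyl-L-arabino-hex-5-enitol, via lactol 8 (not isolated)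
Conditions: TFA/H2O (4:1), 0 °C to rt; evaporation; NaBH4, MeOH, 0 °C
Reagents that add atoms: none
Why: Aqueous acid hydrolysis of the ketal followed by borohydride reduction of the open form of lactol 8 opens the furanose for good, turning sugar C1 into a primary alcohol (the masked C6 aldehyde) and freeing O4, while the electron-poor dibromoalkene resists both reagents and no stereocentre is touched.

Step 8
Reactants: 9 6,6-dibromo-5,6-dideoxy-3-O-methyl-L-arabino-hex-5-enitol
Product: 10 6,6-dibromo-5,6-dideoxy-1,2-O-isopropylidene-3-O-methyl-L-arabino-hex-5-enitol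
Conditions: 2,2-dimethoxypropane, PPTS (cat.), CH2Cl2, rt
Reagents that add atoms: 2,2-dimethoxypropane, COC(C)(C)OC
Why: Thermodynamic ketalisation: the terminal 1,2-dioxolane is favoured over the 2,4-dioxane, which for this anti-1,3-diol would have to be a twist-boat, so O4 should be left as the only free hydroxyl.

Step 9
Reactants: 10 6,6-dibromo-5,6-dideoxy-1,2-O-isopropylidene-3-O-methyl-L-arabino-hex-5-enitol
Product: 11 4-O-acetyl-6,6-dibromo-5,6-dideoxy-1,2-O-isopropylidene-3-O-methyl-L-arabino-hex-5-enitol
Conditions: Ac2O, pyridine, DMAP (cat.), CH2Cl2, 0 °C to rt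
Reagents that add atoms: acetic anhydride, CC(=O)OC(C)=O
Why: DMAP-catalysed acylation of the single free (allylic) hydroxyl installs what becomes the C3 acetate of the target with retention, since only the O–H bond is broken.

Step 10
Reactants: 11 4-O-acetyl-6,6-dibromo-5,6-dideoxy-1,2-O-isopropylidene-3-O-methyl-L-arabino-hex-5-enitol
Product: 12 4-O-acetyl-6,6-dibromo-5,6-dideoxy-3-O-methyl-L-arabino-hex-5-enitol
Conditions: AcOH/H2O (4:1), 40 °C
Reagents that add atoms: none
Why: Mild acid hydrolysis of a terminal dioxolane; the acetate is stable to aqueous acetic acid and its nearest hydroxyl is only 1,3-related, so acyl migration should be slow under non-basic conditions.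

Step 11
Reactants: 12 4-O-acetyl-6,6-dibromo-5,6-dideoxy-3-O-methyl-L-arabino-hex-5-enitol
Product: 13 4-O-acetyl-6,6-dibromo-5,6-dideoxy-3-O-methyl-1,2-bis-O-(triethylsilyl)-L-arabino-hex-5-enitol
Conditions: TESCl (2.5 equiv), imidazole, CH2Cl2, 0 °C to rt
Reagents that add atoms: chlorotriethylsilane, CC[Si](Cl)(CC)CC
Why: Silyl ether formation at both hydroxyls; the primary and the secondary triethylsilyl ether are told apart later by their very different rates in step 17.

Step 12
Reactants: 14 2-methylbut-3-yn-2-ol
Product: 15 triethyl[(2-methylbut-3-yn-2-yl)oxy]silane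
Conditions: TESCl, imidazole, DMAP (cat.), DMF, rt
Reagents that add atoms: chlorotriethylsilane, CC[Si](Cl)(CC)CC
Why: Silylation of the tertiary propargylic alcohol, accessible because the ethynyl group is slim; the ether saves hydride reagent in step 13 and shields the later tertiary allylic alcohol.

Step 13
Reactants: 15 triethyl[(2-methylbut-3-yn-2-yl)oxy]silane, 16 2,3-dibromopropene
Product: 18 {[(3E)-6-bromo-2-methylhepta-3,6-dien-2-yl]oxy}triethylsilane, via alkenylzirconocene chloride 17 (not isolated)
Conditions: Cp2Zr(H)Cl, THF, rt, dark; then 16, CuCl (10 mol %), 0 °C to rt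
Reagents that add atoms: none
Why: Hydrozirconation adds Zr–H syn across the terminal alkyne with zirconium at the unhindered terminus, which sets the E alkene, and copper-catalysed allylation of 17 (transmetalation to an alkenylcopper, SN2 and SN2' attack giving the same product) displaces only the allylic bromide of 16.

Step 14
Reactants: 18 {[(3E)-6-bromo-2-methylhepta-3,6-dien-2-yl]oxy}triethylsilane, 19 trimethylsilylacetylene
Product: 20 triethyl{[(3E)-2-methyl-6-methylidene-8-(trimethylsilyl)oct-3-en-7-yn-2-yl]oxy}silane
Conditions: PdCl2(PPh3)2 (3 mol %), CuI (5 mol %), Et3N, THF, 45 °C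
Reagents that add atoms: none
Why: Sonogashira coupling of the 2-bromo-1-alkene with a terminal alkyne; the silyl cap prevents double coupling and the skipped diene should not be touched by the mild amine base.

Step 15
Reactants: 20 triethyl{[(3E)-2-methyl-6-methylidene-8-(trimethylsilyl)oct-3-en-7-yn-2-yl]oxy}silane
Product: 21 triethyl{[(3E)-2-methyl-6-methylideneoct-3-en-7-yn-2-yl]oxy}silane
Conditions: K2CO3 (cat.), MeOH, rt
Reagents that add atoms: none
Why: Protodesilylation of the alkynyl C–Si bond by catalytic methoxide; the hindered tertiary triethylsilyl ether is stable to K2CO3 in methanol.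

Step 16
Reactants: 13 4-O-acetyl-6,6-dibromo-5,6-dideoxy-3-O-methyl-1,2-bis-O-(triethylsilyl)-L-arabino-hex-5-enitol, 21 triethyl{[(3E)-2-methyl-6-methylideneoct-3-en-7-yn-2-yl]oxy}silane
Product: 22 (2S,3S,4S,5Z,11E)-6-bromo-3-methoxy-13-methyl-9-methylidene-1,2,13-tris(triethylsilyloxy)tetradeca-5,11-dien-7-yn-4-yl acetate
Conditions: 21 (1.05 equiv), PdCl2(dppf) (5 mol %), CuI (5 mol %), iPr2NH, degassed toluene, rt
Reagents that add atoms: none
Why: Trans-selective Sonogashira coupling of a 1,1-dibromoalkene: zerovalent palladium inserts faster into the less hindered C–Br bond trans to the carbon chain, so the alkyne should enter trans to C3 and the surviving bromide stays cis to C3 (Z), while room temperature, one equivalent of alkyne and the wide-bite-angle ligand hold back a second coupling, dehydrobromination and ionisation of the allylic acetate.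

Step 17
Reactants: 22 (2S,3S,4S,5Z,11E)-6-bromo-3-methoxy-13-methyl-9-methylidene-1,2,13-tris(triethylsilyloxy)tetradeca-5,11-dien-7-yn-4-yl acetate
Product: 23 (2R,3S,4S,5Z,11E)-4-acetoxy-6-bromo-3-methoxy-13-methyl-9-methylidene-2,13-bis(triethylsilyloxy)tetradeca-5,11-dien-7-ynal (Z-bromoenyne aldehyde)
Conditions: (COCl)2, DMSO, CH2Cl2, −78 to −40 °C; then Et3N, −78 to 0 °C; used at once
Reagents that add atoms: none
Why: Swern oxidation applied directly to a silyl ether: chlorodimethylsulfonium chloride attacks only the unhindered primary triethylsilyl ether, the alkoxysulfonium salt collapses with base to the aldehyde, the secondary and tertiary silyl ethers stay on, and the cold, short contact with amine should spare the C5 centre and the β-methoxy group.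

Step 18
Reactants: 23 (2R,3S,4S,5Z,11E)-4-acetoxy-6-bromo-3-methoxy-13-methyl-9-methylidene-2,13-bis(triethylsilyloxy)tetradeca-5,11-dien-7-ynal
Product: 25 (1S,4S,5S,6S)-4-hydroxy-6-methoxy-3-[(5E)-7-methyl-3-methylidene-7-(triethylsilyloxy)oct-5-en-1-yn-1-yl]-5-(triethylsilyloxy)cyclohex-2-en-1-yl acetate, via vinylchromium dichloride 24 (not isolated)
Conditions: CrCl2 (8 equiv), NiCl2 (2 mol % of the CrCl2), dry degassed DMF, 0.005 M, slow addition of 23, rt; then H2O
Reagents that add atoms: none
Why: Divalent chromium reduces NiCl2 to zerovalent nickel, which inserts into the C1–Br bond (made more reactive by the conjugated alkyne), passes the alkenyl group on to trivalent chromium and is recycled, so that two CrCl2 are consumed per bromide and vinylchromium 24 adds to the C6 aldehyde. The closest known reaction type is the intramolecular Nozaki–Hiyama–Kishi reaction of haloalkene aldehydes, which is established for sugar-derived cyclohexenols. The ring closes in the 6-exo-trig mode, which is possible only because the metal on C1 is cis to C3, the geometry fixed in step 16. The new C6 centre is controlled by C5: in the half-chair with OMe on C4 and OSiEt3 on C5 equatorial, the C5–O bond is antiperiplanar to the forming C1–C6 bond (polar Felkin–Anh arrangement, the silyl ether being unable to chelate), the carbonyl oxygen then points pseudoaxially, away from the alkynyl group on C1, and the 5,6-cis (anti) diol pattern should result. The step needs chemoselectivity for the aldehyde over acetate, enyne and skipped diene, which the low basicity of organochromium reagents and the lack of any leaving group beta to C1 secure, and it needs cyclisation to beat dimerisation and protonation, which high dilution, dry degassed solvent and a low nickel loading secure. A silyl shift between O5 and O6 in the chromium alkoxide would be without consequence, as both oxygens are freed in step 19.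

Step 19
Reactants: 25 (1S,4S,5S,6S)-4-hydroxy-6-methoxy-3-[(5E)-7-methyl-3-methylidene-7-(triethylsilyloxy)oct-5-en-1-yn-1-yl]-5-(triethylsilyloxy)cyclohex-2-en-1-yl acetate
Product: 26 (1S,4S,5S,6R)-4,5-dihydroxy-3-[(5E)-7-hydroxy-7-methyl-3-methylideneoct-5-en-1-yn-1-yl]-6-methoxycyclohex-2-en-1-yl acetate (CNP0546270.2)
Conditions: HF·pyridine, excess pyridine, THF, 0 °C to rt
Reagents that add atoms: none
Why: Fluoride-mediated desilylation under buffered, weakly acidic conditions should remove both triethylsilyl ethers quickly, should not ionise the tertiary allylic alcohol and leaves the acetate where it is, since C2 is sp2 and O4 is methylated and no adjacent hydroxyl is on offer for acyl transfer.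

Compound list
1 | L-arabinose | O=C[C@H](O)[C@@H](O)[C@@H](O)CO | starting material
2 | 5-O-(tert-butyldiphenylsilyl)-L-arabinofuranose (anomeric mixture) | CC(C)(C)[Si](OC[C@@H]1OC(O)[C@H](O)[C@H]1O)(c1ccccc1)c1ccccc1 | intermediate
3 | 5-O-(tert-butyldiphenylsilyl)-1,2-O-isopropylidene-β-L-arabinofuranose | CC(C)(C)[Si](OC[C@@H]1O[C@@H]2OC(C)(C)O[C@@H]2[C@H]1O)(c1ccccc1)c1ccccc1 | intermediate
4 | 5-O-(tert-butyldiphenylsilyl)-1,2-O-isopropylidene-3-O-methyl-β-L-arabinofuranose | CC(C)(C)[Si](OC[C@@H]1O[C@@H]2OC(C)(C)O[C@@H]2[C@H]1OC)(c1ccccc1)c1ccccc1 | intermediate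
5 | 1,2-O-isopropylidene-3-O-methyl-β-L-arabinofuranose | OC[C@@H]1O[C@@H]2OC(C)(C)O[C@@H]2[C@H]1OC | intermediate
6 | 1,2-O-isopropylidene-3-O-methyl-β-L-arabino-pentodialdo-1,4-furanose | O=C[C@@H]1O[C@@H]2OC(C)(C)O[C@@H]2[C@H]1OC | intermediate
7 | 6,6-dibromo-5,6-dideoxy-1,2-O-isopropylidene-3-O-methyl-β-L-arabino-hex-5-enofuranose | BrC(Br)=C[C@@H]1O[C@@H]2OC(C)(C)O[C@@H]2[C@H]1OC | intermediate
8 | 6,6-dibromo-5,6-dideoxy-3-O-methyl-L-arabino-hex-5-enofuranose (lactol, anomeric mixture, not isolated) | BrC(Br)=C[C@@H]1OC(O)[C@H](O)[C@H]1OC | intermediate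
9 | 6,6-dibromo-5,6-dideoxy-3-O-methyl-L-arabino-hex-5-enitol, (2S,3S,4S)-6,6-dibromo-3-methoxyhex-5-ene-1,2,4-triol | BrC(Br)=C[C@H](O)[C@H](OC)[C@@H](O)CO | intermediate
10 | 6,6-dibromo-5,6-dideoxy-1,2-O-isopropylidene-3-O-methyl-L-arabino-hex-5-enitol | BrC(Br)=C[C@H](O)[C@H](OC)[C@@H]1COC(C)(C)O1 | intermediate
11 | 4-O-acetyl-6,6-dibromo-5,6-dideoxy-1,2-O-isopropylidene-3-O-methyl-L-arabino-hex-5-enitol | BrC(Br)=C[C@H](OC(C)=O)[C@H](OC)[C@@H]1COC(C)(C)O1 | intermediate
12 | 4-O-acetyl-6,6-dibromo-5,6-dideoxy-3-O-methyl-L-arabino-hex-5-enitol | BrC(Br)=C[C@H](OC(C)=O)[C@H](OC)[C@@H](O)CO | intermediate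
13 | 4-O-acetyl-6,6-dibromo-5,6-dideoxy-3-O-methyl-1,2-bis-O-(triethylsilyl)-L-arabino-hex-5-enitol | BrC(Br)=C[C@H](OC(C)=O)[C@H](OC)[C@@H](O[Si](CC)(CC)CC)CO[Si](CC)(CC)CC | intermediate
14 | 2-methylbut-3-yn-2-ol | C#CC(C)(C)O | starting material
15 | triethyl[(2-methylbut-3-yn-2-yl)oxy]silane | C#CC(C)(C)O[Si](CC)(CC)CC | intermediate
16 | 2,3-dibromopropene | C=C(Br)CBr | starting material
17 | chlorobis(cyclopentadienyl)[(1E)-3-methyl-3-(triethylsilyloxy)but-1-en-1-yl]zirconium (not isolated) | CC[Si](CC)(CC)OC(C)(C)/C=C/[Zr+2]Cl.c1cc[cH-]c1.c1cc[cH-]c1 | intermediate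
18 | {[(3E)-6-bromo-2-methylhepta-3,6-dien-2-yl]oxy}triethylsilane | C=C(Br)C/C=C/C(C)(C)O[Si](CC)(CC)CC | intermediate
19 | trimethylsilylacetylene | C#C[Si](C)(C)C | starting material
20 | triethyl{[(3E)-2-methyl-6-methylidene-8-(trimethylsilyl)oct-3-en-7-yn-2-yl]oxy}silane | C=C(C#C[Si](C)(C)C)C/C=C/C(C)(C)O[Si](CC)(CC)CC | intermediate
21 | triethyl{[(3E)-2-methyl-6-methylideneoct-3-en-7-yn-2-yl]oxy}silane | C=C(C#C)C/C=C/C(C)(C)O[Si](CC)(CC)CC | intermediate
22 | (2S,3S,4S,5Z,11E)-6-bromo-3-methoxy-13-methyl-9-methylidene-1,2,13-tris(triethylsilyloxy)tetradeca-5,11-dien-7-yn-4-yl acetate | C=C(C#C/C(Br)=C/[C@H](OC(C)=O)[C@H](OC)[C@@H](O[Si](CC)(CC)CC)CO[Si](CC)(CC)CC)C/C=C/C(C)(C)O[Si](CC)(CC)CC | intermediate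
23 | (2R,3S,4S,5Z,11E)-4-acetoxy-6-bromo-3-methoxy-13-methyl-9-methylidene-2,13-bis(triethylsilyloxy)tetradeca-5,11-dien-7-ynal (precursor of the key step) | C=C(C#C/C(Br)=C/[C@H](OC(C)=O)[C@H](OC)[C@@H](O[Si](CC)(CC)CC)C=O)C/C=C/C(C)(C)O[Si](CC)(CC)CC | intermediate
24 | vinylchromium dichloride derived from 23, CrCl2 unit on C1 cis to C3 (not isolated) | C=C(C#C/C([Cr](Cl)Cl)=C/[C@H](OC(C)=O)[C@H](OC)[C@@H](O[Si](CC)(CC)CC)C=O)C/C=C/C(C)(C)O[Si](CC)(CC)CC | intermediate
25 | (1S,4S,5S,6S)-4-hydroxy-6-methoxy-3-[(5E)-7-methyl-3-methylidene-7-(triethylsilyloxy)oct-5-en-1-yn-1-yl]-5-(triethylsilyloxy)cyclohex-2-en-1-yl acetate (product of the key step) | C=C(C#CC1=C[C@H](OC(C)=O)[C@H](OC)[C@@H](O[Si](CC)(CC)CC)[C@H]1O)C/C=C/C(C)(C)O[Si](CC)(CC)CC | intermediate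
26 | (1S,4S,5S,6R)-4,5-dihydroxy-3-[(5E)-7-hydroxy-7-methyl-3-methylideneoct-5-en-1-yn-1-yl]-6-methoxycyclohex-2-en-1-yl acetate | C=C(C#CC1=C[C@H](OC(C)=O)[C@H](OC)[C@@H](O)[C@H]1O)C/C=C/C(C)(C)O | target

Total step count: 19. Longest linear sequence: 15 steps (steps 1–11 and 16–19, from L-arabinose).

Steps most likely to fail

Step 18: poor facial selectivity in the addition to the C6 aldehyde, because the tether may override the open-chain Felkin–Anh preference. The fallback sets out from 23. The closure is run as in step 18 and the 5,6-trans product, the C6-epimeric alcohol F1, is separated. It is inverted by a Mitsunobu reaction with chloroacetic acid (PPh3, DIAD, toluene, 0 °C), an SN2 displacement of the pseudoequatorial oxyphosphonium group, which should give the 5,6-cis C6 chloroacetate F2. Thiourea and NaHCO3 in ethanol then remove the chloroacetyl group selectively beside the acetate, and the route is rejoined at 25. Inversion is preferred to an oxidation–hydride detour, because small hydrides attack such cyclohexenones axially and would be expected to return the trans isomer.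

Step 16: several processes could spoil the coupling.
- loss of mono-selectivity through a second coupling
- amine-induced dehydrobromination of the Z-bromoenyne
- copper-induced oxidative dimerisation of the alkyne
- ionisation of the allylic acetate by zerovalent palladium

The fallback sets out from 21. Deprotonation (n-BuLi, THF, −78 °C) and transmetalation with ZnBr2 give the alkynylzinc bromide F3. This is joined to 13 in a trans-selective Negishi alkynylation (PdCl2(DPEphos), THF, 0 °C to rt) that needs neither amine nor copper, and the route is rejoined at 22.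

Step 17: the oxidative desilylation could go wrong in three ways.
- incomplete or unselective silyl cleavage
- loss of the tertiary allylic silyl ether through adventitious HCl
- epimerisation at C5 or β-elimination of methanol under the amine

The fallback sets out from 13, before the acid-sensitive side chain is present. PPTS in MeOH/CH2Cl2 at −10 °C should cleave only the primary silyl ether and give the primary alcohol F4. Sonogashira coupling with 21 under the conditions of step 16 gives the hydroxy Z-bromoenyne F5. A buffered Dess–Martin oxidation (DMP, NaHCO3, CH2Cl2, 0 °C), which uses no amine base, rejoins the route at 23.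

Further compounds
F1 | step 18 | C6 epimer of 25 (5,6-trans alcohol) | C=C(C#CC1=C[C@H](OC(C)=O)[C@H](OC)[C@@H](O[Si](CC)(CC)CC)[C@@H]1O)C/C=C/C(C)(C)O[Si](CC)(CC)CC
F2 | step 18 | C6 chloroacetate of 25 (5,6-cis) | C=C(C#CC1=C[C@H](OC(C)=O)[C@H](OC)[C@@H](O[Si](CC)(CC)CC)[C@H]1OC(=O)CCl)C/C=C/C(C)(C)O[Si](CC)(CC)CC
F3 | step 16 | alkynylzinc bromide derived from 21 | C=C(C#C[Zn]Br)C/C=C/C(C)(C)O[Si](CC)(CC)CC
F4 | step 17 | 4-O-acetyl-6,6-dibromo-5,6-dideoxy-3-O-methyl-2-O-(triethylsilyl)-L-arabino-hex-5-enitol | BrC(Br)=C[C@H](OC(C)=O)[C@H](OC)[C@@H](O[Si](CC)(CC)CC)CO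
F5 | step 17 | primary alcohol corresponding to 22 (free hydroxyl on C6) | C=C(C#C/C(Br)=C/[C@H](OC(C)=O)[C@H](OC)[C@@H](O[Si](CC)(CC)CC)CO)C/C=C/C(C)(C)O[Si](CC)(CC)CC
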